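**Retrosynthetic overview**

1. The diacetate comes from the diol and its acetonide; the exocyclic methylene comes from Wittig methylenation of a ketone made from an alkyl Grignard reagent and the Weinreb amide of (S)-isopropylideneglyceric acid, which supplies the acetoxy-bearing stereocentre.
2. The chain is joined next to the ring by Wittig olefination and hydrogenation of (2R)-2,6,6-trimethyloxane-2-carbaldehyde with a phosphonium salt from (R)-citronellyl bromide, which supplies the methyl-bearing stereocentre.
3. The only ring, the oxane, is formed first and in one operation from methyl pyruvate and the silyl dienol ether of mesityl oxide: copper-catalysed enantioselective Mukaiyama aldol addition, then acid-triggered 6-endo oxa-Michael closure (a formal oxa-[4+2]). This makes ring bonds C2–C3 and O1–C6 and sets the quaternary stereocentre.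
4. Enabling feature: in the oxane ring, O1–C2 (C2 is the quaternary carbon with methyl and chain) is a masked ketone C=O whose neighbouring chain carbon can be carried as an ester, and C3–C4–C5–C6, ending in the gem-dimethyl carbon C6, is the skeleton of mesityl oxide (nucleophilic α'-carbon, electrophilic β-carbon) with C4 carried as a ketone.
5. Temporary groups: the C4 ring ketone (removed through its tosylhydrazone) and the ester (reduced to the aldehyde that becomes the first chain carbon).

Key step: step 2

Remark: the sense of induction in step 2 is assumed by analogy with the established model for [Cu(t-Bu-box)](OTf)2 pyruvate aldol additions, in which the (S,S)-ligand leads to si-face attack and (S) adducts; the (R,R)-ligand is therefore specified. Compounds 1, 4, 11 and 19 and all reagents are purchased.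

Step 1
Reactants: 1 mesityl oxide (4-methylpent-3-en-2-one)
Product: 3 4-methyl-2-(trimethylsilyloxy)penta-1,3-diene, via lithium dienolate 2 (not isolated)
Conditions: LiN(i-Pr)2, THF, −78 °C; then Me3SiCl, −78 °C to rt
Reagents that add atoms: chlorotrimethylsilane, C[Si](C)(C)Cl
Why: Kinetic deprotonation of the enone at the α'-methyl group by the hindered lithium amide and O-silylation of the cross-conjugated dienolate (silyl enol ether formation) should give the 2-silyloxy diene, in which only the terminal CH2 is nucleophilic.

Step 2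
Reactants: 3 4-methyl-2-(trimethylsilyloxy)penta-1,3-diene; 4 methyl pyruvate
Product: 7 methyl (2R)-2,6,6-trimethyl-4-oxooxane-2-carboxylate, via silyl aldol adduct 5 (not isolated), via hydroxy enone 6 (not isolated)
Conditions: [Cu((R,R)-t-Bu-box)](OTf)2 (10 mol %; t-Bu-box = 2,2'-(propane-2,2-diyl)bis(4-tert-butyl-4,5-dihydro-1,3-oxazole)), THF, −78 °C; then evaporate, CF3CO2H/H2O (9:1) in CH2Cl2, 0 °C to rt
Reagents that add atoms: none
Why: Methyl pyruvate should bind through its ketone and ester oxygens to the divalent copper centre in a square-planar chelate whose tert-butyl groups block the si face of the ketone, so that the terminal CH2 of enolsilane 3 attacks the re face in an open-transition-state Mukaiyama aldol addition with silyl transfer (adduct 5, new C–C bond at the future quaternary ring carbon); aqueous CF3CO2H then frees the tertiary alcohol (6) and protonates the β,β-dimethyl enone, which the hydroxyl captures at the gem-dimethyl β-carbon to form the ring C–O bond. The closest known reaction types are the [Cu(t-Bu-box)](OTf)2-catalysed enantioselective aldol additions of ketone-derived enolsilanes to pyruvate esters (the stepwise aldol/cyclisation mode of hetero-Diels–Alder reactions of α-keto esters with 2-silyloxy dienes) and the acid-mediated cyclisation of phorone-type β'-hydroxy β,β-dimethyl enones to 2,2-dimethyloxan-4-ones. The oxane ring closes in the 6-endo-trig oxa-Michael mode, so that the two events together amount to a formal oxa-[4+2] cycloaddition. The only new stereocentre, the quaternary C2 with methyl and ester, is set by the chiral ligand (catalyst control) and, having no α-hydrogen, cannot be eroded by the acid. The step needs enantiofacial selectivity at the ketone, which two-point chelation of the 1,2-dicarbonyl unit secures, and site selectivity in both partners, which the cross-conjugated enolsilane (one nucleophilic carbon) and closure at the tertiary enone carbon (no smaller-ring alternative) secure.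

Step 3
Reactants: 7 methyl (2R)-2,6,6-trimethyl-4-oxooxane-2-carboxylate
Product: 9 methyl (2R)-2,6,6-trimethyloxane-2-carboxylate, via tosylhydrazone 8 (not isolated)
Conditions: TsNHNH2, MeOH, 50 °C; evaporate; catecholborane, CHCl3, 0 °C to rt; then NaOAc·3H2O, reflux
Reagents that add atoms: none
Why: Condensation to tosylhydrazone 8, hydroboration of its C=N bond and acetate-triggered loss of sulfinate and N2 from the resulting diazene (Caglioti-type tosylhydrazone reduction, Kabalka variant) should turn the ring ketone into CH2 under mild conditions that spare the ester, the ring ether and the quaternary stereocentre.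

Step 4
Reactants: 9 methyl (2R)-2,6,6-trimethyloxane-2-carboxylate
Product: 10 (2R)-2,6,6-trimethyloxane-2-carbaldehyde
Conditions: i-Bu2AlH (1.1 equiv), CH2Cl2, −78 °C; aqueous KNaC4H4O6 work-up
Reagents that add atoms: none
Why: Partial reduction of the ester at −78 °C should stop at the aldehyde because the α-alkoxy group stabilises the tetrahedral aluminium hemiacetal until work-up, and the quaternary stereocentre cannot epimerise.

Step 5
Reactants: 11 (R)-citronellyl bromide [(6R)-8-bromo-2,6-dimethyloct-2-ene]
Product: 13 (4R)-6-bromo-4-methylhexan-1-ol, via bromo aldehyde 12 (not isolated)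
Conditions: O3, CH2Cl2/MeOH, −78 °C; then NaBH4, −78 to 0 °C
Reagents that add atoms: ozone, [O-][O+]=O
Why: Ozonolysis of the electron-rich trisubstituted alkene and borohydride reduction of the intermediate aldehyde 12 should give the primary alcohol while the primary bromide and the methyl-bearing stereocentre stay untouched.

Step 6
Reactants: 13 (4R)-6-bromo-4-methylhexan-1-ol
Product: 14 [(3R)-6-hydroxy-3-methylhexyl]triphenylphosphonium bromide
Conditions: PPh3, MeCN, reflux
Reagents that add atoms: triphenylphosphine, c1ccc(cc1)P(c1ccccc1)c1ccccc1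
Why: SN2 quaternisation of triphenylphosphine by the unhindered primary bromide (phosphonium salt formation) should proceed cleanly in the presence of the free hydroxyl group.

Step 7
Reactants: 14 [(3R)-6-hydroxy-3-methylhexyl]triphenylphosphonium bromide; 10 (2R)-2,6,6-trimethyloxane-2-carbaldehyde
Product: 16 (4R,6Z)-4-methyl-7-[(2R)-2,6,6-trimethyloxan-2-yl]hept-6-en-1-ol, via alkoxide ylide 15 (not isolated)
Conditions: NaN(SiMe3)2 (2.1 equiv), THF, −78 to 0 °C; then 10, −78 °C to rt; aqueous work-up
Reagents that add atoms: none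
Why: Wittig olefination of the non-enolisable α-alkoxy aldehyde with the unstabilised ylide, whose hydroxyl is carried as the sodium alkoxide, should give mainly the Z-alkene, and the geometry is irrelevant because the double bond is saturated in the next step.

Step 8
Reactants: 16 (4R,6Z)-4-methyl-7-[(2R)-2,6,6-trimethyloxan-2-yl]hept-6-en-1-ol
Product: 17 (4S)-4-methyl-7-[(2S)-2,6,6-trimethyloxan-2-yl]heptan-1-ol
Conditions: H2 (1 atm), PtO2, EtOAc, rt
Reagents that add atoms: none
Why: Heterogeneous hydrogenation over platinum should saturate the disubstituted alkene with little tendency to hydrogenolyse the allylic tertiary C–O bond, and no stereocentre is touched (both descriptors change only because the CIP priorities change).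

Step 9
Reactants: 17 (4S)-4-methyl-7-[(2S)-2,6,6-trimethyloxan-2-yl]heptan-1-ol
Product: 18 (2S)-2-[(4S)-7-bromo-4-methylheptyl]-2,6,6-trimethyloxane
Conditions: CBr4, PPh3, CH2Cl2, 0 °C
Reagents that add atoms: tetrabromomethane, BrC(Br)(Br)Br
Why: The Appel reaction should convert the primary alcohol into the bromide under neutral conditions that leave the tertiary ring ether intact.

Step 10
Reactants: 19 methyl (4S)-2,2-dimethyl-1,3-dioxolane-4-carboxylate
Product: 20 (4S)-N-methoxy-N,2,2-trimethyl-1,3-dioxolane-4-carboxamide
Conditions: MeNH(OMe)·HCl, i-PrMgCl, THF, −20 °C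
Reagents that add atoms: N,O-dimethylhydroxylamine hydrochloride, CNOC.Cl
Why: Aminolysis of the methyl ester by the chloromagnesium amide of N,O-dimethylhydroxylamine (Weinreb amide formation) at low temperature should occur without enolisation of the α-alkoxy stereocentre.

Step 11
Reactants: 18 (2S)-2-[(4S)-7-bromo-4-methylheptyl]-2,6,6-trimethyloxane; 20 (4S)-N-methoxy-N,2,2-trimethyl-1,3-dioxolane-4-carboxamide
Product: 22 (5S)-1-[(4S)-2,2-dimethyl-1,3-dioxolan-4-yl]-5-methyl-8-[(2S)-2,6,6-trimethyloxan-2-yl]octan-1-one, via Grignard reagent 21 (not isolated)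
Conditions: Mg, I2 (cat.), THF, 40 °C; then 20, THF, 0 °C; aqueous NH4Cl
Reagents that add atoms: none
Why: In this Weinreb ketone synthesis the Grignard reagent 21 should add once, because the five-membered magnesium chelate of the tetrahedral adduct prevents over-addition and enolisation, so the α-alkoxy stereocentre is retained.

Step 12
Reactants: 22 (5S)-1-[(4S)-2,2-dimethyl-1,3-dioxolan-4-yl]-5-methyl-8-[(2S)-2,6,6-trimethyloxan-2-yl]octan-1-one
Product: 23 (4R)-2,2-dimethyl-4-{(6R)-6-methyl-9-[(2S)-2,6,6-trimethyloxan-2-yl]non-1-en-2-yl}-1,3-dioxolane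
Conditions: Ph3PCH3Br, KN(SiMe3)2, THF, 0 °C; then 22, −78 to 0 °C
Reagents that add atoms: methyltriphenylphosphonium bromide, C[P+](c1ccccc1)(c1ccccc1)c1ccccc1.[Br-]
Why: Wittig methylenation with the non-stabilised ylide at low temperature should convert the ketone into the 1,1-disubstituted alkene faster than it enolises, as is usual for acetonide-protected α,β-dihydroxy ketones, so the allylic stereocentre keeps its configuration.

Step 13
Reactants: 23 (4R)-2,2-dimethyl-4-{(6R)-6-methyl-9-[(2S)-2,6,6-trimethyloxan-2-yl]non-1-en-2-yl}-1,3-dioxolane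
Product: 24 (2R,7R)-7-methyl-3-methylidene-10-[(2S)-2,6,6-trimethyloxan-2-yl]decane-1,2-diol
Conditions: AcOH/H2O/THF (3:1:1), 40 °C
Reagents that add atoms: none
Why: Mild acid hydrolysis of the isopropylidene acetal should free the 1,2-diol without ionising the allylic C–O bond or opening the tertiary ring ether.

Step 14
Reactants: 24 (2R,7R)-7-methyl-3-methylidene-10-[(2S)-2,6,6-trimethyloxan-2-yl]decane-1,2-diol
Product: 25 (2R,7R)-7-methyl-3-methylidene-10-[(2S)-2,6,6-trimethyloxan-2-yl]decane-1,2-diyl diacetate (CNP0136694.1)
Conditions: Ac2O, pyridine, DMAP (cat.), CH2Cl2, rt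
Reagents that add atoms: acetic anhydride, CC(=O)OC(C)=O
Why: DMAP-catalysed acylation should esterify the primary and the secondary allylic hydroxyl group and give the target diacetate with all three stereocentres in place.

**Compound list**

1 | mesityl oxide (4-methylpent-3-en-2-one) | CC(=O)C=C(C)C | starting material
2 | lithium 4-methylpenta-1,3-dien-2-olate | [Li+].[O-]C(=C)C=C(C)C | intermediate (not isolated)
3 | 4-methyl-2-(trimethylsilyloxy)penta-1,3-diene | C=C(O[Si](C)(C)C)C=C(C)C | intermediate
4 | methyl pyruvate | CC(=O)C(=O)OC | starting material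
5 | methyl (2R)-2,6-dimethyl-4-oxo-2-(trimethylsilyloxy)hept-5-enoate | COC(=O)[C@@](O[Si](C)(C)C)(C)CC(=O)C=C(C)C | intermediate (not isolated)
6 | methyl (2R)-2-hydroxy-2,6-dimethyl-4-oxohept-5-enoate | COC(=O)[C@@](O)(C)CC(=O)C=C(C)C | intermediate (not isolated)
7 | methyl (2R)-2,6,6-trimethyl-4-oxooxane-2-carboxylate | COC(=O)[C@@]1(C)CC(=O)CC(C)(C)O1 | intermediate
8 | methyl (2R)-2,6,6-trimethyl-4-[2-(4-methylbenzenesulfonyl)hydrazinylidene]oxane-2-carboxylate (C=N isomers) | COC(=O)[C@@]1(C)CC(=NNS(=O)(=O)c2ccc(C)cc2)CC(C)(C)O1 | intermediate (not isolated)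
9 | methyl (2R)-2,6,6-trimethyloxane-2-carboxylate | COC(=O)[C@@]1(C)CCCC(C)(C)O1 | intermediate
10 | (2R)-2,6,6-trimethyloxane-2-carbaldehyde | O=C[C@@]1(C)CCCC(C)(C)O1 | intermediate
11 | (R)-citronellyl bromide, (6R)-8-bromo-2,6-dimethyloct-2-ene | BrCC[C@H](C)CCC=C(C)C | starting material
12 | (4R)-6-bromo-4-methylhexanal | BrCC[C@H](C)CCC=O | intermediate (not isolated)
13 | (4R)-6-bromo-4-methylhexan-1-ol | BrCC[C@H](C)CCCO | intermediate
14 | [(3R)-6-hydroxy-3-methylhexyl]triphenylphosphonium bromide | OCCC[C@@H](C)CC[P+](c1ccccc1)(c1ccccc1)c1ccccc1.[Br-] | intermediate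
15 | sodium (4R)-4-methyl-6-(triphenyl-λ5-phosphanylidene)hexan-1-olate | [Na+].[O-]CCC[C@@H](C)CC=P(c1ccccc1)(c1ccccc1)c1ccccc1 | intermediate (not isolated)
16 | (4R,6Z)-4-methyl-7-[(2R)-2,6,6-trimethyloxan-2-yl]hept-6-en-1-ol | OCCC[C@@H](C)C/C=C\[C@@]1(C)CCCC(C)(C)O1 | intermediate
17 | (4S)-4-methyl-7-[(2S)-2,6,6-trimethyloxan-2-yl]heptan-1-ol | OCCC[C@@H](C)CCC[C@@]1(C)CCCC(C)(C)O1 | intermediate
18 | (2S)-2-[(4S)-7-bromo-4-methylheptyl]-2,6,6-trimethyloxane | BrCCC[C@@H](C)CCC[C@@]1(C)CCCC(C)(C)O1 | intermediate
19 | methyl (4S)-2,2-dimethyl-1,3-dioxolane-4-carboxylate | COC(=O)[C@@H]1COC(C)(C)O1 | starting material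
20 | (4S)-N-methoxy-N,2,2-trimethyl-1,3-dioxolane-4-carboxamide | CON(C)C(=O)[C@@H]1COC(C)(C)O1 | intermediate
21 | bromo{(4S)-4-methyl-7-[(2S)-2,6,6-trimethyloxan-2-yl]heptyl}magnesium | Br[Mg]CCC[C@@H](C)CCC[C@@]1(C)CCCC(C)(C)O1 | intermediate (not isolated)
22 | (5S)-1-[(4S)-2,2-dimethyl-1,3-dioxolan-4-yl]-5-methyl-8-[(2S)-2,6,6-trimethyloxan-2-yl]octan-1-one | O=C(CCC[C@@H](C)CCC[C@@]1(C)CCCC(C)(C)O1)[C@@H]2COC(C)(C)O2 | intermediate
23 | (4R)-2,2-dimethyl-4-{(6R)-6-methyl-9-[(2S)-2,6,6-trimethyloxan-2-yl]non-1-en-2-yl}-1,3-dioxolane | C=C(CCC[C@@H](C)CCC[C@@]1(C)CCCC(C)(C)O1)[C@@H]2COC(C)(C)O2 | intermediate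
24 | (2R,7R)-7-methyl-3-methylidene-10-[(2S)-2,6,6-trimethyloxan-2-yl]decane-1,2-diol | C=C(CCC[C@@H](C)CCC[C@@]1(C)CCCC(C)(C)O1)[C@H](CO)O | intermediate
25 | (2R,7R)-7-methyl-3-methylidene-10-[(2S)-2,6,6-trimethyloxan-2-yl]decane-1,2-diyl diacetate | C=C(CCC[C@@H](C)CCC[C@@]1(C)CCCC(C)(C)O1)[C@H](COC(C)=O)OC(C)=O | target

**Step count and risks**

Total step count: 14. Longest linear sequence: 11 steps (steps 1, 2, 3, 4, 7, 8, 9, 11, 12, 13, 14).

Steps most likely to fail:

Step 2. Under acid, the 6-endo ring closure may be overtaken by retro-aldol cleavage or dehydration of the tertiary aldol, and facial discrimination may be lower for this enolsilane than for those already known. The fallback takes the quaternary stereocentre from the chiral pool and forms only the ring C–O bond. It does not set out from a numbered compound: it replaces compounds 1 to 9, begins with purchased (R)-linalool F1 and comes back to the route at compound 10. Intramolecular alkoxymercuration of the trisubstituted alkene by the tertiary hydroxyl (Hg(OAc)2, THF, rt) should give acetoxy[(6R)-6-ethenyl-2,2,6-trimethyloxan-3-yl]mercury F2. Reductive demercuration (NaBH4, aqueous NaOH) should give (2R)-2-ethenyl-2,6,6-trimethyloxane F3, and ozonolysis of the vinyl group (O3, CH2Cl2, −78 °C; PPh3) should give 10.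

Step 3. The diazene may eliminate instead of being reduced (giving a ring alkene), or acid during hydrazone formation may open the β-alkoxy ketone by β-elimination. The fallback sets out from 7 and comes back at 9. Thioketalisation with ethane-1,2-dithiol (BF3·OEt2 cat., CH2Cl2, 0 °C) should give methyl (7R)-7,9,9-trimethyl-8-oxa-1,4-dithiaspiro[4.5]decane-7-carboxylate F4. Hydrogenolytic desulfurisation with Raney nickel (Ni) in EtOH at reflux should then give 9 without any diazene intermediate.

Step 12. The basic ylide may enolise the α-alkoxy ketone, with loss of configuration at the acetonide-bearing carbon or β-elimination of the acetonide oxygen. The fallback avoids the α-alkoxy ketone and sets the carbinol stereocentre with a tartrate; it sets out from 18 and comes back at 24.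
- Displacement of the bromide with LiC≡CH·H2N(CH2)2NH2 in DMSO should give (2S)-2,6,6-trimethyl-2-[(4R)-4-methylnon-8-yn-1-yl]oxane F5.
- Zirconium-catalysed carboalumination (Me3Al, Cp2ZrCl2 cat., CH2Cl2) and trapping of the alkenylalane with paraformaldehyde should give (2E,7R)-3,7-dimethyl-10-[(2S)-2,6,6-trimethyloxan-2-yl]dec-2-en-1-ol F6.
- Sharpless asymmetric epoxidation (Ti(Oi-Pr)4, L-(+)-diethyl tartrate, t-BuOOH, 4 Å molecular sieves, CH2Cl2, −20 °C) should give [(2S,3S)-3-methyl-3-{(4S)-4-methyl-7-[(2S)-2,6,6-trimethyloxan-2-yl]heptyl}oxiran-2-yl]methanol F7.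
- Isomerisation of the epoxide by deprotonation at its methyl group with Et2AlNC9H18 (diethylaluminium 2,2,6,6-tetramethylpiperidide, excess, toluene, 0 °C) should give 24, since the C–O bond of the secondary carbinol is not touched.

Further compounds
F1 | step 2 | (R)-linalool, (3R)-3,7-dimethylocta-1,6-dien-3-ol (purchased starting material of the fallback) | C=C[C@@](O)(C)CCC=C(C)C
F2 | step 2 | acetoxy[(6R)-6-ethenyl-2,2,6-trimethyloxan-3-yl]mercury (epimers at C3) | C=C[C@@]1(C)CCC([Hg]OC(C)=O)C(C)(C)O1
F3 | step 2 | (2R)-2-ethenyl-2,6,6-trimethyloxane | C=C[C@@]1(C)CCCC(C)(C)O1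
F4 | step 3 | methyl (7R)-7,9,9-trimethyl-8-oxa-1,4-dithiaspiro[4.5]decane-7-carboxylate | COC(=O)[C@@]1(C)CC2(CC(C)(C)O1)SCCS2
F5 | step 12 | (2S)-2,6,6-trimethyl-2-[(4R)-4-methylnon-8-yn-1-yl]oxane | C#CCCC[C@@H](C)CCC[C@@]1(C)CCCC(C)(C)O1
F6 | step 12 | (2E,7R)-3,7-dimethyl-10-[(2S)-2,6,6-trimethyloxan-2-yl]dec-2-en-1-ol | OC/C=C(\C)CCC[C@@H](C)CCC[C@@]1(C)CCCC(C)(C)O1
F7 | step 12 | [(2S,3S)-3-methyl-3-{(4S)-4-methyl-7-[(2S)-2,6,6-trimethyloxan-2-yl]heptyl}oxiran-2-yl]methanol | OC[C@@H]1O[C@@]1(C)CCC[C@@H](C)CCC[C@@]2(C)CCCC(C)(C)O2
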